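## Structural features

The target is a bisabolane-type C15 triol diester. A fully substituted cyclohexane (C1–C6) is joined through C1 to the sp2 carbon C7 of an exocyclic methylene, and C7 carries the chain C8(OH)–C9H2–C10(O-angeloyl)–C11(CH3)2OH. The ring holds five stereocentres, four of them contiguous: C1 (side chain), C3 (OH), C4 (CH3 and tertiary OH), C5 (angelate) and C6 (OH). O4, O5, O6 and the C1 substituent lie on one face (β) and O3 on the other, so C3/C4 is a trans-diaxial diol and C4/C5/C6 an all-cis triol whose O6 is cis to the bulky C1 group. In the chain, C8 and C10 are 1,3-anti (8R,10R) and are insulated from the ring stereocentres by C7, so the ring cannot control them. The fragile groups are the two (Z)-2-methylbut-2-enoates (they isomerise to tiglates with nucleophiles, base or heat and migrate to neighbouring free hydroxyls), the allylic C8 carbinol next to a 1,1-disubstituted alkene, and the two tertiary alcohols. The real difficulties are the contra-steric O6/C1 cis relation, telling O5 and O10 (acylated) from O3, O6 and O8 (free), and setting C8/C10 remotely. The key step exploits the C8(O)–C9H2–C10(O) unit next to the C11 carbinol: it is the retron of a 2-isoxazoline from a C8 nitrile oxide and a terminal alkene, and the C11 hydroxyl is the handle that ties the alkene to a chiral zinc template.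

## Logic of the disconnections

28 ⇒ 27. The O3–Si and O6–Si bonds are cut last. Both esters must be in place before O3 and O6 are freed, and buffered fluoride is the one deprotection that Z-enoates tolerate. The demand is a non-basic fluoride source, because O5→O6 acyl migration and Z→E isomerisation are base-promoted.

27 ⇒ 26 + 24. The C8–H bond and the O10–acyl bond are cut together. Hydride delivery from an O10-bound hemiacetal removes the C8 stereocentre and the second ester in one move and makes a protecting group at O8 unnecessary. The forward step must form a hemiacetal at a hindered carbinol and must not isomerise 24.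

24 ⇒ 23 ⇒ 20. Two C–H bonds at the carbonyl carbon are adjusted (aldehyde to alcohol to acid). This traces the C5 aldehyde to the stable, purchasable acid. Neither forward step may touch the Z alkene.

26 ⇒ 22. The C8=O and O10–H groups are reconnected as C8=N–O10. A β-hydroxy α-methylene ketone is too prone to dehydration, oxa-Michael closure and enolisation to be carried or made by aldol chemistry, so it is stored as the heterocycle. The forward N–O cleavage must spare three alkenes and an enoate, and the imine must be hydrolysed only after the reductant is spent.

22 ⇒ 19 + 20. The O5–acyl bond is cut here because 19 has a single secondary hydroxyl (O4 and O11 are tertiary). Acylation then needs no selectivity, and no O8 hydroxyl exists yet. The demand is esterification of a hindered alcohol without a nucleophilic catalyst.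

19 ⇒ 18. The two acetal C–O bonds at O4 and O5 are restored. The acetonide is removed directly after the cycloaddition, when only two hindered silyl ethers and an acid-stable heterocycle are present. The acid must open a cis-fused dioxolane without cleaving secondary silyl ethers.

18 ⇒ 17 + 16. C8–C9 and O–C10 are cut. This splits the molecule into the complete ring fragment and a C5 alcohol and removes C10. The forward step must control the alkene face by reagent, since the ring stereocentres are remote, and must keep the dipole from dimerising.

17 ⇒ 15 ⇒ 14 ⇒ 13. The C8–Cl bond and then the C8=N bond are removed. This is the standard route from an aldehyde to a nitrile oxide. The chlorination must take the oxime carbon and not the vinyl group.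

13 ⇒ 11 (through 12). The C8–O bonds are cut, which returns the isopropenyl group. C7, its methylene and C8 are then already present in 1. The allylic oxidation must choose the methyl group over the C1 methine.

11 ⇒ 10. Both O–Si bonds are cut together; one reagent covers the two remaining hydroxyls. The demand is a silylating agent strong enough for two axial, hindered alcohols.

10 ⇒ 9. The O6–benzoyl bond is restored. The ester is kept until the acetonide is on, so that O6 cannot take part in acetal formation and no ketone is present when base is used.

9 ⇒ 8. The acetal C–O bonds are cut. The acetonide is the device that tells O5 from O3 and O6: only O4/O5 is a free cis-diol. The forward step needs only mild acid.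

8 ⇒ 7. The C3–O bond from water is cut, giving the epoxide. This removes C3 as an independent stereocentre. The opening must occur at C3 with inversion and not at the tertiary C4.

7 ⇒ 6. The oxirane C–O bonds are cut to the alkene. The 5β-hydroxyl must deliver the oxygen to its own face and leave the isopropenyl group alone.

6 ⇒ 5. The C5–H bond is cut to the enone. The hydride must add 1,2 and from the α face.

5 ⇒ 4. The C6–O bond is exchanged with inversion. Oxygen can only be put on C6 anti to the C1 substituent, so the cis relation has to come from a substitution. The forward step needs an SN2 reaction at an α-keto carbinol without epimerisation.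

4 ⇒ 1. The C6–O bond is cut, leading to the commercial terpene 1, which supplies C1 in the correct absolute configuration and all ten carbons of the ring fragment.

## Other disconnections considered

Alternative 1: The cut runs through C1–C2 and C5–C6. Isoprene A1 and 2,2-dimethyl-1,3-dioxin-4-one A2 would combine in a Lewis-acid-promoted Diels–Alder reaction to the cis-fused lactone acetal A3, whose carbonyl carbon is C7 and whose acetal oxygen is O6.
- **In favour:** the suprafacial addition fixes the C1/C6 cis relation as the ring forms, from two cheap achiral components, and places the C3=C4 alkene and its methyl correctly. On this point A3 would be the better plan, since the chosen route needs a hydroxylation and a separate inversion (steps 1 and 2) for the same relation.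
- **Against:** A2 is a β-alkoxy enoate and a reluctant dienophile. The "para" regiochemistry is only a preference. The absolute configuration would need a chiral Lewis acid or auxiliary, whereas 1 supplies C1 for nothing. A3 lacks O3, O4 and O5, so an allylic oxidation plus the chemistry of steps 4 and 5 would still be needed.
- **Structure:** C7 is at the carboxyl level and must become the alkene carbon bearing C8–C11, so the C8/C10 problem stays unsolved; in the chosen plan C7, its methylene and C8 come with the isopropenyl group.
- **Mechanism:** both plans rest on a stereospecific concerted cycloaddition, here for the ring, there for the chain.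
- **Step economy:** the ring would be reached sooner, but the C7 homologation and the missing enantiocontrol should cancel that gain.

Alternative 2: The cut is C2–C3. A D-hexose-derived 2-C-methyl 6-deoxyhex-5-enopyranoside A4 with a 3,4-acetonide would undergo HgCl2- or PdCl2-mediated Ferrier carbocyclization (hydroxymetallation of the enol ether, ring opening, intramolecular aldol) to the hydroxy cyclohexanone A5.
- **In favour:** O4, O5, O6 and the C4 methyl would come from the sugar in the all-cis array, and the new C3 hydroxyl is expected trans to O5, as the target requires. Four ring stereocentres would thus be set without an inversion or an epoxide opening; here the alternative is at least the equal of the chosen plan.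
- **Against:** C1 emerges as a ketone. The whole C7–C11 chain must then be attached at a hindered, α-oxygenated carbonyl, and the C1–H centre (cis to O6) set afterwards with no secure facial control. A5 is a β-hydroxy ketone that can eliminate, and A4 needs a long protecting-group sequence.
- **Structure:** the chosen plan never forms a C–C bond at the ring, because 1 brings C1 and C7 already joined.
- **Mechanism:** the Ferrier step is a stepwise aldol controlled by a chair transition state, well behaved but less rigid than a cycloaddition.
- **Step economy:** the two routes to the ring are comparable; the alternative falls behind once the side chain is counted.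

Alternative 3: The cut is C4–C5. Keto aldehyde A6 would be cyclised by a triazolium-derived N-heterocyclic carbene; the acyl-anion equivalent from the C5 aldehyde adds to the C4 methyl ketone to give the 2-hydroxy-2-methylcyclohexanone A7.
- **In favour:** the ring and the tertiary carbinol C4 form in one metal-free catalytic step. A7 has O3 and O6 silylated and C5 as a ketone, so after reduction O5 would be the only free secondary hydroxyl. On protecting-group economy this is better than the chosen plan, which spends steps 6, 7 and 13 on that distinction.
- **Against:** A6 needs three stereocentres (C1, C3, C6) built in an open chain. C6 is α to the aldehyde and β to the ester, so epimerisation and β-elimination threaten under the basic carbene conditions. The C4 configuration and the later hydride face at C5 rest on substrate control that is hard to predict. C7 is again a carboxyl carbon.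
- **Structure and mechanism:** the chosen plan relays the C1 configuration of 1 around the ring through cyclic steps that each have a clear model; the alternative concentrates the stereochemical risk in one reversible umpolung addition.
- **Step economy:** the alternative is likely longer once A6 and the chain are included.

Key step: step 12

Remark on names: ring atoms are C1 (side chain), C2 (CH2), C3, C4 (methyl), C5, C6; chain atoms are C7 (=CH2), C8, C9, C10, C11. β is the ring face of the C1 substituent and α the opposite face.
Remark on chemistry: (Z)-2-methylbut-2-enal is assumed not to be a dependable catalogue item and is made from angelic acid.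
Remark on chemistry: the zinc tartrate template is assumed to show, with the tertiary alcohol 16, the face selectivity known for allyl alcohol, where the (R,R)-ester leads to the (R)-carbinol isoxazoline.

## Route

Step 1
Reactants: 1 (S)-carvone
Product: 4 6α-hydroxycarvone (5R,6R; hydroxyl trans to the isopropenyl group), via trimethylsilyl dienol ether 2 (not isolated), via 6α-trimethylsilyloxy ketone 3 (not isolated)
Conditions: LDA, THF, −78 °C, then Me3SiCl; crude 2, mCPBA, NaHCO3, CH2Cl2, −20 °C; then 1 M HCl, THF, 0 °C
Reagents that add atoms: 3-chloroperoxybenzoic acid, OOC(=O)c1cccc(Cl)c1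
Why: Kinetic deprotonation at the α′-methylene (C6) and silylation give the cross-conjugated dienol ether, whose electron-rich C5=C6 bond is epoxidised first (Rubottom oxidation); the peracid approaches anti to the adjacent isopropenyl group, so the new C6–O bond is α, and acid removes the migrated silyl group.

Step 2
Reactants: 4 6α-hydroxycarvone
Product: 5 6β-benzoyloxycarvone (5R,6S; benzoate cis to the isopropenyl group)
Conditions: PhCO2H, PPh3, DIAD, THF, 0 °C to rt
Reagents that add atoms: benzoic acid, OC(=O)c1ccccc1
Why: Mitsunobu reaction: the ketol oxygen is activated as an alkoxyphosphonium ion and displaced by benzoate in an SN2 step accelerated by the adjacent carbonyl, which inverts C6 to the β configuration; a benzoate is used because it migrates less readily than more electron-poor esters in the following steps.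

Step 3
Reactants: 5 6β-benzoyloxycarvone
Product: 6 1β-isopropenyl-4-methylcyclohex-3-ene-5β,6β-diol 6-benzoate
Conditions: NaBH4, CeCl3·7H2O, MeOH, −78 °C
Reagents that add atoms: none
Why: Luche reduction gives clean 1,2-reduction; with the isopropenyl group equatorial the 6β-benzoate is axial, so hydride enters axially from the α face, anti to that C–O bond (steric and Felkin–Anh arguments agree, as in the reduction of carvone to cis-carveol), and the 5β-alcohol cis to O6 should result.

Step 4
Reactants: 6 allylic alcohol
Product: 7 3β,4β-epoxy-1β-isopropenyl-4α-methylcyclohexane-5β,6β-diol 6-benzoate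
Conditions: VO(acac)2 (cat.), t-BuOOH, CH2Cl2, 0 °C to rt
Reagents that add atoms: tert-butyl hydroperoxide, CC(C)(C)OO
Why: Hydroxyl-directed epoxidation: the vanadium alkoxide of the 5β-allylic alcohol delivers the peroxide oxygen to its own face of the trisubstituted C3=C4 bond, while the isopropenyl alkene, which has no free hydroxyl within reach, should be left alone.

Step 5
Reactants: 7 epoxy alcohol
Product: 8 1β-isopropenyl-4α-methylcyclohexane-3α,4β,5β,6β-tetrol 6-benzoate
Conditions: HClO4 (cat.), THF/H2O, 0 °C to rt
Reagents that add atoms: water, O
Why: Acid-catalysed epoxide hydrolysis follows the trans-diaxial (Fürst–Plattner) course: in the half-chair with the isopropenyl group equatorial, water can enter axially only at the secondary C3 from the α face, and the electron-withdrawing O5 disfavours cation character at C4; C3 is therefore inverted (3α-OH) and C4 keeps its β oxygen, as for the limonene oxide isomer of the same relative configuration.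

Step 6
Reactants: 8 triol benzoate
Product: 9 4β,5β-O-isopropylidene acetal of 8 (3α-OH free; 6β-benzoate)
Conditions: Me2C(OMe)2, PPTS (cat.), CH2Cl2, rt
Reagents that add atoms: 2,2-dimethoxypropane, COC(C)(C)OC
Why: Acid-catalysed acetal exchange selects the only free cis-1,2-diol (O4/O5); the trans-diaxial O3/O4 pair cannot bridge and O6 is blocked by the benzoate, which is why the ester is kept to this point.

Step 7
Reactants: 9 acetonide benzoate
Product: 10 4β,5β-O-isopropylidene-1β-isopropenyl-4α-methylcyclohexane-3α,4β,5β,6β-tetrol (3α,6β-diol)
Conditions: NaOMe (cat.), MeOH, rt to 40 °C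
Reagents that add atoms: none
Why: Base-catalysed transesterification removes the benzoate now that no enolisable ketone and no migration-prone neighbouring hydroxyl is present; the acetonide is stable to methoxide.

Step 8
Reactants: 10 diol
Product: 11 3α,6β-bis(tert-butyldimethylsilyl) ether of 10
Conditions: TBSOTf, 2,6-lutidine, CH2Cl2, 0 °C to rt
Reagents that add atoms: tert-butyldimethylsilyl trifluoromethanesulfonate, CC(C)(C)[Si](C)(C)OS(=O)(=O)C(F)(F)F
Why: Silylation with a silyl triflate and a hindered base covers both axial secondary hydroxyls in one operation, so that the dipole precursor has no free hydroxyl to compete for zinc in the key step.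

Step 9
Reactants: 11 bis-silyl ether
Product: 13 enal (11 with the isopropenyl methyl oxidised to CHO: 2-substituted acrylaldehyde), via allylic alcohol 12 (not isolated)
Conditions: SeO2 (cat.), t-BuOOH, CH2Cl2, rt; then Dess–Martin periodinane, NaHCO3, CH2Cl2, 0 °C
Reagents that add atoms: tert-butyl hydroperoxide, CC(C)(C)OO (oxygen relayed by selenium dioxide, O=[Se]=O)
Why: Allylic oxidation with SeO2 (ene reaction, then [2,3]-sigmatropic shift) of a 1,1-disubstituted alkene should take the methyl group in preference to the hindered ring methine and return the double bond to its place; Dess–Martin oxidation then converges the alcohol and any aldehyde already formed onto the enal.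

Step 10
Reactants: 13 enal
Product: 14 (E)-aldoxime of 13
Conditions: NH2OH·HCl, pyridine, EtOH, rt
Reagents that add atoms: hydroxylamine hydrochloride, NO.Cl
Why: Oxime formation: for a 2-substituted acrolein under buffered conditions, condensation at the aldehyde is faster than conjugate addition and should give the E-aldoxime.

Step 11
Reactants: 14 oxime
Product: 15 (Z)-hydroximoyl chloride (C8 bears Cl and =N–OH)
Conditions: NCS, DMF, 0 °C to rt
Reagents that add atoms: N-chlorosuccinimide, O=C1CCC(=O)N1Cl
Why: Electrophilic chlorination of the aldoxime carbon by N-chlorosuccinimide gives the hydroximoyl chloride, the storable precursor of the nitrile oxide; the hindered, electron-poor vinyl group is not expected to compete.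

Step 12
Reactants: 15 hydroximoyl chloride; 16 2-methylbut-3-en-2-ol
Product: 18 (10R)-isoxazoline [3-(1-ring-substituted vinyl)-5-(2-hydroxypropan-2-yl)-4,5-dihydroisoxazole with 5R configuration], via nitrile oxide 17 (not isolated)
Conditions: 16 (excess), Et2Zn, diisopropyl (R,R)-tartrate, CHCl3, 0 °C; Et2Zn; then 15 (slow addition), 1,4-dioxane, 0 °C
Reagents that add atoms: none
Why: The ethylzinc species removes HCl from 15 and releases nitrile oxide 17 at zinc; 17 then adds in a concerted suprafacial [3+2] fashion to the terminal alkene of the zinc alkoxide of 16, joining the dipole carbon C8 to C9 and the dipole oxygen to C10. The closest known reaction type is the diethylzinc/tartrate-ester-mediated asymmetric nitrile oxide cycloaddition to allylic alcohols; a conjugated dipole and a tertiary carbinol widen its scope without changing the reaction type. The single ring formed, the 2-isoxazoline, closes by intermolecular 1,3-dipolar cycloaddition, both sigma bonds being made in the same step. The single new stereocentre, C10, is under reagent control: the zinc tartrate template holds the alkoxide and the nitrile oxide oxygen together and exposes one alkene face, and the (R,R)-ester is chosen because it leads to the (R)-carbinol isoxazoline with allyl alcohol, the priority order at C10 being the same here. Regioselectivity (oxygen to C10) is inherent in monosubstituted alkenes and is reinforced by the tether through zinc. Chemoselectivity is needed against dimerisation of 17 to the furoxan and against addition to its own vinyl group; slow addition of 15 to an excess of the preformed alkoxide complex and the shielding of the ring-bound alkene should secure it. The ring stereocentres are too remote to reinforce or oppose the template, and 15 carries no free hydroxyl that could compete for zinc.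

Step 13
Reactants: 18 isoxazoline
Product: 19 isoxazoline 4β,5β-diol (acetonide removed; O3 and O6 silylated; O11 free)
Conditions: TFA/H2O (9:1), CH2Cl2, 0 °C
Reagents that add atoms: none
Why: Acid-catalysed acetal hydrolysis, placed where the molecule holds only two hindered secondary silyl ethers and an acid-stable isoxazoline, so that no allylic oxygen or ester is exposed to the acid; short contact at 0 °C should spare the silyl ethers.

Step 14
Reactants: 19 diol; 20 angelic acid
Product: 22 isoxazoline 5-O-angelate, via mixed anhydride 21 (not isolated)
Conditions: 20, 2,4,6-trichlorobenzoyl chloride, Et3N, toluene, rt; then 19, toluene, 80 °C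
Reagents that add atoms: none
Why: Yamaguchi esterification through the mixed anhydride: O5 is the only secondary hydroxyl in 19 (O4 and O11 are tertiary), so no selectivity problem arises; DMAP is left out because its conjugate addition–elimination would isomerise the Z-enoate to the tiglate.

Step 15
Reactants: 20 angelic acid
Product: 23 (Z)-2-methylbut-2-en-1-ol
Conditions: LiAlH4, Et2O, 0 °C
Reagents that add atoms: none
Why: Hydride reduction of the carboxylic acid to the primary allylic alcohol; addition occurs at the carboxylate carbon only, so the trisubstituted alkene and its Z geometry are kept.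

Step 16
Reactants: 23 (Z)-2-methylbut-2-en-1-ol
Product: 24 (Z)-2-methylbut-2-enal
Conditions: Dess–Martin periodinane, NaHCO3, CH2Cl2, 0 °C; cold bulb-to-bulb transfer, used at once
Reagents that add atoms: none
Why: Buffered Dess–Martin oxidation is neutral and cold, which avoids acid- or base-promoted Z to E isomerisation of the labile enal.

Step 17
Reactants: 22 isoxazoline 5-O-angelate
Product: 26 (10R)-10,11-dihydroxy-8-oxo compound (β-hydroxy α-methylene ketone; O5 angelate; O3 and O6 silylated), via hydroxy imine 25 (not isolated)
Conditions: SmI2, THF, 0 °C; then B(OH)3, MeOH/H2O, rt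
Reagents that add atoms: water, O
Why: Single-electron reduction by SmI2 cleaves the weak N–O bond of the conjugated isoxazoline to the β-hydroxy imine, which boric acid hydrolyses only after the reductant is consumed, so the enone never meets SmI2; the conditions spare the alkenes and the enoate that hydrogenolytic methods would endanger (Mo(CO)6 in wet MeCN is the thermal alternative), and C10 is untouched.

Step 18
Reactants: 26 β-hydroxy enone; 24 (Z)-2-methylbut-2-enal
Product: 27 3,6-bis-O-(tert-butyldimethylsilyl) derivative of the target (8R-hydroxyl free; O5 and O10 angelates)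
Conditions: 24 (excess), SmI2 (30 mol %), THF, −10 °C
Reagents that add atoms: none
Why: Evans–Tishchenko reduction: the samarium alkoxide of the C10 hydroxyl adds to the aldehyde, and the hemiacetal passes its hydride to the samarium-bound C8 ketone through a chair-like six-membered transition state, which sets the 8,10-anti relation (8R from 10R) and leaves the oxidised aldehyde on O10 as the angelate; the mechanism itself tells O8 from O10, so no protecting group is needed.

Step 19
Reactants: 27 bis-silyl ether
Product: 28 target CNP0108485.1 (1R,3S,4R,5S,6S,8R,10R in the numbering used here)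
Conditions: HF·pyridine, pyridine, THF, 0 °C to rt
Reagents that add atoms: none
Why: Fluoride-mediated cleavage of the two silyl ethers under buffered, non-basic conditions, so that neither acyl migration to the newly freed neighbouring hydroxyls nor Z to E isomerisation of the angelates is promoted.

## Compound list

1 | (S)-carvone | CC1=CC[C@@H](CC1=O)C(C)=C | starting material
2 | trimethylsilyl dienol ether of 1 (5-silyloxy-3,5-diene) | CC(=C)[C@H]1CC=C(C)C(O[Si](C)(C)C)=C1 | intermediate
3 | 6α-trimethylsilyloxycarvone | CC(=C)[C@H]1CC=C(C)C(=O)[C@@H]1O[Si](C)(C)C | intermediate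
4 | 6α-hydroxycarvone, (5R,6R)-6-hydroxy-2-methyl-5-(prop-1-en-2-yl)cyclohex-2-en-1-one | CC(=C)[C@H]1CC=C(C)C(=O)[C@@H]1O | intermediate
5 | 6β-benzoyloxycarvone, (5R,6S) | CC(=C)[C@H]1CC=C(C)C(=O)[C@H]1OC(=O)c1ccccc1 | intermediate
6 | 1β-isopropenyl-4-methylcyclohex-3-ene-5β,6β-diol 6-benzoate | CC(=C)[C@H]1CC=C(C)[C@@H](O)[C@H]1OC(=O)c1ccccc1 | intermediate
7 | 3β,4β-epoxy-1β-isopropenyl-4α-methylcyclohexane-5β,6β-diol 6-benzoate | CC(=C)[C@H]1C[C@H]2O[C@@]2(C)[C@@H](O)[C@H]1OC(=O)c1ccccc1 | intermediate
8 | 1β-isopropenyl-4α-methylcyclohexane-3α,4β,5β,6β-tetrol 6-benzoate | CC(=C)[C@H]1C[C@H](O)[C@@](C)(O)[C@@H](O)[C@H]1OC(=O)c1ccccc1 | intermediate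
9 | 4β,5β-O-isopropylidene acetal of 8 | CC(=C)[C@H]1C[C@H](O)[C@@]2(C)OC(C)(C)O[C@H]2[C@H]1OC(=O)c1ccccc1 | intermediate
10 | 4β,5β-O-isopropylidene-1β-isopropenyl-4α-methylcyclohexane-3α,4β,5β,6β-tetrol | CC(=C)[C@H]1C[C@H](O)[C@@]2(C)OC(C)(C)O[C@H]2[C@H]1O | intermediate
11 | 3α,6β-bis(tert-butyldimethylsilyl) ether of 10 | CC(=C)[C@H]1C[C@H](O[Si](C)(C)C(C)(C)C)[C@@]2(C)OC(C)(C)O[C@H]2[C@H]1O[Si](C)(C)C(C)(C)C | intermediate
12 | allylic alcohol (11 with the isopropenyl methyl as CH2OH) | C=C(CO)[C@H]1C[C@H](O[Si](C)(C)C(C)(C)C)[C@@]2(C)OC(C)(C)O[C@H]2[C@H]1O[Si](C)(C)C(C)(C)C | intermediate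
13 | enal (2-ring-substituted acrylaldehyde) | C=C(C=O)[C@H]1C[C@H](O[Si](C)(C)C(C)(C)C)[C@@]2(C)OC(C)(C)O[C@H]2[C@H]1O[Si](C)(C)C(C)(C)C | intermediate
14 | (E)-aldoxime of 13 | C=C(/C=N/O)[C@H]1C[C@H](O[Si](C)(C)C(C)(C)C)[C@@]2(C)OC(C)(C)O[C@H]2[C@H]1O[Si](C)(C)C(C)(C)C | intermediate
15 | (Z)-hydroximoyl chloride | C=C(/C(Cl)=N/O)[C@H]1C[C@H](O[Si](C)(C)C(C)(C)C)[C@@]2(C)OC(C)(C)O[C@H]2[C@H]1O[Si](C)(C)C(C)(C)C | intermediate
16 | 2-methylbut-3-en-2-ol | C=CC(C)(C)O | starting material
17 | ring-bound 2-substituted acrylonitrile oxide | C=C(C#[N+][O-])[C@H]1C[C@H](O[Si](C)(C)C(C)(C)C)[C@@]2(C)OC(C)(C)O[C@H]2[C@H]1O[Si](C)(C)C(C)(C)C | intermediate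
18 | (10R)-isoxazoline, 3-(1-ring-substituted vinyl)-5-(2-hydroxypropan-2-yl)-2-isoxazoline | C=C(C1=NO[C@@H](C(C)(C)O)C1)[C@H]1C[C@H](O[Si](C)(C)C(C)(C)C)[C@@]2(C)OC(C)(C)O[C@H]2[C@H]1O[Si](C)(C)C(C)(C)C | intermediate
19 | isoxazoline 4β,5β-diol (acetonide removed) | C=C(C1=NO[C@@H](C(C)(C)O)C1)[C@H]1C[C@H](O[Si](C)(C)C(C)(C)C)[C@@](C)(O)[C@@H](O)[C@H]1O[Si](C)(C)C(C)(C)C | intermediate
20 | angelic acid, (Z)-2-methylbut-2-enoic acid | C/C=C(/C)C(=O)O | starting material
21 | angelic 2,4,6-trichlorobenzoic anhydride | C/C=C(/C)C(=O)OC(=O)c1c(Cl)cc(Cl)cc1Cl | intermediate
22 | isoxazoline 5-O-angelate | C=C(C1=NO[C@@H](C(C)(C)O)C1)[C@H]1C[C@H](O[Si](C)(C)C(C)(C)C)[C@@](C)(O)[C@@H](OC(=O)/C(C)=C\C)[C@H]1O[Si](C)(C)C(C)(C)C | intermediate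
23 | (Z)-2-methylbut-2-en-1-ol | C/C=C(/C)CO | intermediate
24 | (Z)-2-methylbut-2-enal | C/C=C(/C)C=O | intermediate
25 | (10R)-10,11-dihydroxy-8-imine | C=C(C(=N)C[C@@H](O)C(C)(C)O)[C@H]1C[C@H](O[Si](C)(C)C(C)(C)C)[C@@](C)(O)[C@@H](OC(=O)/C(C)=C\C)[C@H]1O[Si](C)(C)C(C)(C)C | intermediate
26 | (10R)-10,11-dihydroxy-8-oxo compound (β-hydroxy α-methylene ketone) | C=C(C(=O)C[C@@H](O)C(C)(C)O)[C@H]1C[C@H](O[Si](C)(C)C(C)(C)C)[C@@](C)(O)[C@@H](OC(=O)/C(C)=C\C)[C@H]1O[Si](C)(C)C(C)(C)C | intermediate
27 | 3,6-bis-O-(tert-butyldimethylsilyl) derivative of the target | C=C([C@H](O)C[C@@H](OC(=O)/C(C)=C\C)C(C)(C)O)[C@H]1C[C@H](O[Si](C)(C)C(C)(C)C)[C@@](C)(O)[C@@H](OC(=O)/C(C)=C\C)[C@H]1O[Si](C)(C)C(C)(C)C | intermediate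
28 | CNP0108485.1 | C=C([C@H](O)C[C@@H](OC(=O)/C(C)=C\C)C(C)(C)O)[C@H]1C[C@H](O)[C@@](C)(O)[C@@H](OC(=O)/C(C)=C\C)[C@H]1O | target

## Step count and least certain steps

Total step count: 19. Longest linear sequence: 17 steps (steps 1–14 and 17–19, from 1); steps 15 and 16 form a two-step side branch from 20.

**Step 12 (key step).** The tertiary zinc alkoxide of 16 may bind the tartrate template poorly. That would erode or reverse facial selectivity and slow the cycloaddition enough for the nitrile oxide to dimerise. Exchanging the (R,R)- for the (S,S)-ester would correct a reversed sense. The fallback gives up reagent control. It sets out from 15 and returns to 18: the nitrile oxide would be released with Et3N (slow addition, CH2Cl2) in the presence of excess 16, which should give 18 together with its C10 epimer F1. The two are diastereomers because of the ring stereocentres and would be separated by chromatography.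

**Step 18.** Hemiacetal formation at the hindered C10 carbinol may be slow with an α-branched enal. This would leave time for Z to E isomerisation of 24, for oxa-Michael closure of 26 and for 1,3-acyl migration. The fallback separates reduction from acylation; it sets out from 26 and returns at 28. Hydroxyl-directed Evans–Saksena reduction (Me4NBH(OAc)3, MeCN/AcOH, −30 °C) would give the 8,10-anti diol F2. Silylation with Et3SiCl and imidazole at −20 °C would take the less hindered allylic O8 and give the 8-O-triethylsilyl ether F3. Yamaguchi esterification with 20, as in step 14, would then give the bis-angelate F4, and the conditions of step 19 would remove all three silyl groups to reach 28.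

**Step 14.** O5 is equatorial but flanked by a quaternary carbon and an axial silyl ether. Acylation by the mixed anhydride may therefore stall, and prolonged heating invites Z to E isomerisation. The fallback acylates the alkoxide instead of the neutral alcohol; it sets out from 19 and returns to 22. Deprotonation with LiHMDS (THF, −78 °C) and addition of preformed angelic anhydride F5 (from 20 and DCC) should acylate the secondary alkoxide at low temperature.

**Step 9.** The allylic oxidation may be sluggish or attack the ring methine C1, and the acidic selenium species may loosen the acetonide. The fallback replaces oxygen transfer by halogen transfer; it sets out from 11 and returns to 13. Ene-type chlorination (NaOCl, CeCl3·7H2O, CH2Cl2/H2O, 0 °C) would give the allylic chloride F6. Oxidation with N-methylmorpholine N-oxide and catalytic NaI (MeCN, 50 °C) would then convert the chloromethyl group into the aldehyde.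

**Step 2.** The alkoxyphosphonium ion lies α to a ketone, so elimination is possible, and the cis acyloxy ketone may epimerise back to the more stable trans isomer under the basic betaine. The fallback separates activation from displacement; it sets out from 4 and returns to 5. Mesylation (MsCl, Et3N, CH2Cl2, −20 °C) would give the mesylate F7, and caesium benzoate with 18-crown-6 in toluene would displace it with inversion.

## Further compounds

F1 | step 12 | C10 epimer (10S) of isoxazoline 18 | C=C(C1=NO[C@H](C(C)(C)O)C1)[C@H]1C[C@H](O[Si](C)(C)C(C)(C)C)[C@@]2(C)OC(C)(C)O[C@H]2[C@H]1O[Si](C)(C)C(C)(C)C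
F2 | step 18 | (8R,10R)-8,10,11-triol with O5 angelate and O3, O6 silyl ethers | C=C([C@H](O)C[C@@H](O)C(C)(C)O)[C@H]1C[C@H](O[Si](C)(C)C(C)(C)C)[C@@](C)(O)[C@@H](OC(=O)/C(C)=C\C)[C@H]1O[Si](C)(C)C(C)(C)C
F3 | step 18 | 8-O-triethylsilyl ether of F2 | C=C([C@H](O[Si](CC)(CC)CC)C[C@@H](O)C(C)(C)O)[C@H]1C[C@H](O[Si](C)(C)C(C)(C)C)[C@@](C)(O)[C@@H](OC(=O)/C(C)=C\C)[C@H]1O[Si](C)(C)C(C)(C)C
F4 | step 18 | 8-O-triethylsilyl-3,6-bis-O-(tert-butyldimethylsilyl) derivative of the target | C=C([C@H](O[Si](CC)(CC)CC)C[C@@H](OC(=O)/C(C)=C\C)C(C)(C)O)[C@H]1C[C@H](O[Si](C)(C)C(C)(C)C)[C@@](C)(O)[C@@H](OC(=O)/C(C)=C\C)[C@H]1O[Si](C)(C)C(C)(C)C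
F5 | step 14 | angelic anhydride | C/C=C(/C)C(=O)OC(=O)/C(C)=C\C
F6 | step 9 | allylic chloride (11 with the isopropenyl group as 3-chloroprop-1-en-2-yl) | C=C(CCl)[C@H]1C[C@H](O[Si](C)(C)C(C)(C)C)[C@@]2(C)OC(C)(C)O[C@H]2[C@H]1O[Si](C)(C)C(C)(C)C
F7 | step 2 | 6α-methanesulfonyloxycarvone | CC(=C)[C@H]1CC=C(C)C(=O)[C@@H]1OS(C)(=O)=O
A1 | alternative 1 | isoprene | C=CC(C)=C
A2 | alternative 1 | 2,2-dimethyl-1,3-dioxin-4-one | CC1(C)OC=CC(=O)O1
A3 | alternative 1 | cis-fused 2,2,7-trimethyl-4a,5,8,8a-tetrahydrobenzo[d][1,3]dioxin-4-one | O=C1OC(C)(C)O[C@@H]2CC(C)=CC[C@H]12
A4 | alternative 2 | methyl 6-deoxy-3,4-O-isopropylidene-2-C-methylhex-5-enopyranoside (2-OH, O3 and O4 all cis; methoxy trans to them) | C=C1O[C@H](OC)[C@@](C)(O)[C@H]2OC(C)(C)O[C@@H]12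
A5 | alternative 2 | C1-ketone carbocycle with C3 and C4 hydroxyls and C5,C6 acetonide | O=C1C[C@H](O)[C@@](C)(O)[C@H]2OC(C)(C)O[C@@H]12
A6 | alternative 3 | methyl 2-[1-(tert-butyldimethylsilyloxy)-2-oxoethyl]-4-(tert-butyldimethylsilyloxy)-5-oxohexanoate (open-chain keto aldehyde) | COC(=O)[C@@H](C[C@H](O[Si](C)(C)C(C)(C)C)C(C)=O)[C@H](O[Si](C)(C)C(C)(C)C)C=O
A7 | alternative 3 | methyl 4-hydroxy-4-methyl-3-oxo-2,5-bis(tert-butyldimethylsilyloxy)cyclohexane-1-carboxylate | COC(=O)[C@H]1C[C@H](O[Si](C)(C)C(C)(C)C)[C@@](C)(O)C(=O)[C@H]1O[Si](C)(C)C(C)(C)C
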